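**West run.** E, the substrate, gives D on the way to Z with J present as catalyst, and we want the most D this flask holds.

common to all: E 1.5 M
- west: J 21 mol%; run made earlier
- flask: J 14 mol%; time 15 d

west run (percent of the E charged)

| time / d | D / % | Z / % |
|---|---|---|
| 0.333 | 28.1 | 29.3 |
| 0.833 | 7.0 | 55.3 |
| 1.67 | 0.6 | 62.0 |
| 2.50 | 1.1 | 62.2 |
| 3.00 | 0.4 | 63.2 |
| 5.00 | 0 | 62.2 |

(each reading ± 0.5 percentage points)

- when, up to 15 d, the flask holds most D
- the amount of D, in percent of the E charged, at that time

**Fastest rung.** In the west run Z reads a plateau of 62.2 % of the charge at 5.00 d. The part of that plateau still missing from D + Z at 0.333 d gives a filling rate of 7.69 d⁻¹.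

**Slower rung.** Between the first two readings D falls at 2.78 d⁻¹, slower than it fills. This pseudo-first-order tail rate is what we carry.

**Slowest rung.** In the west run Z then reads between 62.0 % and 63.2 % up to 5.00 d.

**Our reckoning.** For two steps in line, D peaks at ln(fill/tail)/(fill − tail), and its height is the plateau times exp(−tail × that time). No earlier run varies J, so we guess: the plateau and filling rate stay, and the tail rate follows the loading, to 1.85 d⁻¹ in this flask. That puts our peak at 0.244 d, with 39.6 % of the charge as D.

**The forecast.** It gives 33 % at 0.29 d, and it rests on this: “Assuming both steps are first order in J”. One difference is that we leave the filling rate unscaled.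

**Result.** This flask holds most D at 0.187 d, with 39.7 % of the charge, earlier than our 0.244 d. At that moment E still stands at 18.1 % and the other product, G, at 30.9 %.

    E → D (k = 8.25 × 10⁻⁵ s⁻¹)
    J + D → J + Z (k = 1.12 × 10⁻⁴ M⁻¹ s⁻¹)
    E + D → G (k = 5.19 × 10⁻⁵ M⁻¹ s⁻¹)

**Next flask.** For a neighbour charged with 24 mol% of J we scale the tail rate to 3.18 d⁻¹, so we reckon its peak at 33.4 %. The most D that neighbour holds is 34.9 %.

The runs are simulated from invented constants, and the scatter is random.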